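**Plan**

- Numbering: ring C1 (ketone), C2 (methyl-bearing oxirane carbon), C3 (oxirane CH), C4 (CH2), C5 (side-chain carbon), C6 (tiglate carbon); side chain C7 (with exocyclic methylene C7'), C8 (ketone), C9=C10, C11 (carbinol). Tiglate = (E)-2-methylbut-2-enoate.
- Enabling feature: the side-chain ketone C8 on the six-membered carbocycle is flanked by two alkenyl carbons, C7 of the C7=C7' unit on ring carbon C5 and C9 of the E-alkene C9=C10. C8 can therefore be introduced as carbon monoxide between an alkenyl electrophile and an alkenyl nucleophile.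
- Cuts: the C1 ketone goes back to a silyl-protected carbinol; C7–C8 and C8–C9 are cut together (C7 enol triflate, CO, E-alkenylstannane); the triflate goes back to an acetyl group and on to the isopropenyl group of (R)-carvone; the O6–acyl bond, the oxirane and the C6–O bond are cut last.
- Forward order: the carbocycle is that of (R)-carvone. The C6 oxygen, the tiglate, the C1 carbinol and the oxirane (the only ring formed) are installed, the isopropenyl group is cut down to the C7 enol triflate, the C8–C11 chain is joined in one carbonylative step, and the C1 ketone is unveiled at the end.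
- Stereochemistry: C5 comes from (R)-carvone; C6 from peracid attack anti to the C5 substituent; the temporary C1 carbinol from axial hydride delivery; C2/C3 from epoxidation directed syn to that carbinol, hence cis to the C5 chain. Both E alkenes come from tiglic acid and from a syn-hydrostannylation.

Key step: step 9

Remark: the target SMILES is read as oxirane cis to the C5 side chain and tiglate trans to it. Locants in all compound names follow the numbering above, so descriptors change where substituent priorities change, not where configuration changes.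

**Route**

Step 1
Reactants: 1 (R)-carvone
Product: 4 (5S,6S)-6-hydroxycarvone (C6 hydroxyl trans to the isopropenyl group), via trimethylsilyl dienol ether 2 (not isolated), via 6-trimethylsilyloxy ketone 3 (not isolated)
Conditions: LiN(i-Pr)2, THF, −78 °C; Me3SiCl, −78 → 0 °C; mCPBA, hexane, −15 °C → rt; 1 M HCl, THF, 0 °C
Reagents that add atoms: mCPBA, O=C(OO)c1cccc(Cl)c1 (the C6 oxygen); Me3SiCl, C[Si](C)(C)Cl (silicon held only in 2 and 3)
Why: Rubottom oxidation: kinetic deprotonation at C6 and O-silylation give the cross-conjugated dienol ether 2, whose electron-rich C1=C6 bond should be epoxidised well ahead of the isopropenyl group and from the face opposite the neighbouring C5 substituent, so that silyl migration (3) and acid hydrolysis leave the C6 hydroxyl trans to C5 (6S), which is also the arrangement favoured at equilibrium.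

Step 2
Reactants: 4 (5S,6S)-6-hydroxycarvone; 5 tiglic acid
Product: 6 (5S,6S)-6-(tigloyloxy)carvone
Conditions: DCC, DMAP (cat.), CH2Cl2, 0 °C → rt
Reagents that add atoms: none
Why: Steglich esterification of the secondary α-ketol with tiglic acid under DMAP catalysis should acylate O6 without touching a stereocentre and with the E geometry of 5 kept.

Step 3
Reactants: 6 (5S,6S)-6-(tigloyloxy)carvone
Product: 7 (1S,5S,6S)-1-hydroxy-2-methyl-5-(prop-1-en-2-yl)cyclohex-2-en-6-yl tiglate (1-OH cis to the isopropenyl group and trans to the tiglate)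
Conditions: NaBH4, CeCl3·7H2O, MeOH, −78 °C
Reagents that add atoms: none
Why: Luche reduction: the CeCl3-activated borohydride adds 1,2 to the enone and, by axial delivery to the half-chair in which the C5 and C6 substituents are pseudo-equatorial, should place the new C1 hydroxyl cis to the isopropenyl group and trans to the tiglate (1S), while the low temperature keeps the ester from migrating and the conjugated ester is not reduced.

Step 4
Reactants: 7 allylic alcohol
Product: 8 (1R,2R,3S,5S,6S)-2,3-epoxy-1-hydroxy-2-methyl-5-(prop-1-en-2-yl)cyclohexan-6-yl tiglate (oxirane and 1-OH on the face of the C5 substituent)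
Conditions: VO(acac)2 (cat.), t-BuOOH, CH2Cl2, 0 °C → rt
Reagents that add atoms: tert-butyl hydroperoxide, CC(C)(C)OO
Why: Hydroxyl-directed epoxidation: the vanadium alkoxide of the C1 hydroxyl delivers the peroxide oxygen to the same face of C2=C3, which sets C2 and C3 with the oxirane cis to the C1 hydroxyl and hence cis to the C5 substituent, while the remote isopropenyl group and the electron-poor tiglate alkene should stay untouched.

Step 5
Reactants: 8 epoxy alcohol
Product: 9 (1R,2S,3S,5S,6S)-2,3-epoxy-2-methyl-5-(prop-1-en-2-yl)-1-(triethylsilyloxy)cyclohexan-6-yl tiglate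
Conditions: Et3SiCl, imidazole, DMF, 0 °C → rt
Reagents that add atoms: triethylsilyl chloride, CC[Si](Cl)(CC)CC
Why: Silyl ether formation parks C1 at the carbinol level, so that neither an acidic C6–H nor an α,β-epoxy ketone is present in the enolisation and palladium steps; no stereocentre changes.

Step 6
Reactants: 9 silyl ether
Product: 10 (1R,2S,3S,5R,6S)-5-acetyl-2,3-epoxy-2-methyl-1-(triethylsilyloxy)cyclohexan-6-yl tiglate
Conditions: OsO4 (cat.), NaIO4, 2,6-lutidine, dioxane/H2O, rt
Reagents that add atoms: OsO4, O=[Os](=O)(=O)=O (transfers the oxygen), renewed by NaIO4, [Na+].[O-]I(=O)(=O)=O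
Why: Lemieux–Johnson oxidation: the 1,1-disubstituted isopropenyl alkene is far more reactive towards OsO4 than the conjugated, trisubstituted tiglate alkene (the same discrimination that lets the isopropenyl group of carvone be cleaved beside its enone), and 2,6-lutidine keeps the medium near neutral for the silyl ether and the oxirane.

Step 7
Reactants: 10 methyl ketone
Product: 11 (1R,2S,3S,5R,6S)-2,3-epoxy-2-methyl-1-(triethylsilyloxy)-5-[1-(trifluoromethylsulfonyloxy)ethenyl]cyclohexan-6-yl tiglate (C7 enol triflate)
Conditions: N-(5-chloropyridin-2-yl)bis(trifluoromethanesulfonimide), then KN(SiMe3)2 added dropwise, THF, −78 °C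
Reagents that add atoms: N-(5-chloropyridin-2-yl)bis(trifluoromethanesulfonimide), O=S(=O)(N(c1ccc(Cl)cn1)S(=O)(=O)C(F)(F)F)C(F)(F)F
Why: Kinetic enolate O-sulfonylation: the hindered amide base removes a proton from the methyl group of the α-branched methyl ketone, not from the C5 methine, and because the triflyl donor is already present the terminal enolate should be trapped at −78 °C before it can exchange to the C5 enolate (which would expel the tiglate) or attack the ester, so C5 is not epimerised.

Step 8
Reactants: 12 2-methylbut-3-yn-2-ol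
Product: 13 (E)-2-methyl-4-(tributylstannyl)but-3-en-2-ol
Conditions: Bu3SnH, PdCl2(PPh3)2 (cat.), THF, 0 °C → rt
Reagents that add atoms: tributyltin hydride, CCCC[SnH](CCCC)CCCC
Why: Palladium-catalysed hydrostannylation: syn addition of Sn–H across the terminal alkyne, with tin going to the unhindered terminal carbon away from the tertiary carbinol, fixes the E geometry of the alkenylstannane.

Step 9
Reactants: 11 C7 enol triflate; 13 (E)-alkenylstannane; 14 carbon monoxide
Product: 15 (1R,2S,3S,5S,6S)-2,3-epoxy-5-[(4E)-6-hydroxy-6-methyl-3-oxohepta-1,4-dien-2-yl]-2-methyl-1-(triethylsilyloxy)cyclohexan-6-yl tiglate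
Conditions: Pd(PPh3)4 (cat.), LiCl, CO (1–3 atm), THF, 55 °C, 13 added slowly
Reagents that add atoms: none
Why: Zerovalent palladium adds oxidatively to the C7–O bond of 11, chloride replaces triflate on divalent palladium, CO inserts into the Pd–C7 bond to give the acyl complex, the alkenyl group of 13 is transferred from tin with retention of its E geometry, and reductive elimination forms C8–C9, so that C7–C8 and C8–C9 are both made in one operation. The closest known reaction type is the carbonylative Stille coupling of enol triflates with alkenylstannanes to divinyl ketones. No ring is closed and no stereocentre is created; the C9=C10 geometry is that of the stannane and the ring stereocentres are untouched under these neutral conditions. The selectivity needed is CO insertion ahead of direct alkenyl–alkenyl coupling, which the hindered, α-branched alkenylpalladium intermediate (slow to transmetalate), the CO atmosphere, LiCl and slow addition of 13 should secure. C1 is held as its silyl ether so that no α,β-epoxy ketone and no acidic C6–H meet zerovalent palladium, and the tiglate is homoallylic, so it cannot ionise to an allylpalladium species. The free tertiary alcohol of 13 is tolerated, and the oxirane, the ester and the silyl ether are spectators.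

Step 10
Reactants: 15 silyl-protected dienone
Product: 16 (1R,2R,3S,5S,6S)-2,3-epoxy-1-hydroxy-5-[(4E)-6-hydroxy-6-methyl-3-oxohepta-1,4-dien-2-yl]-2-methylcyclohexan-6-yl tiglate
Conditions: HF·pyridine, pyridine, THF, 0 °C
Reagents that add atoms: none
Why: Fluoride-mediated desilylation under mildly acidic, buffered conditions, chosen so that the freed C1 hydroxyl stays protonated and neither takes over the tiglate nor adds to the enone, and so that the oxirane, the tertiary alcohol and the ester remain intact.

Step 11
Reactants: 16 C1 carbinol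
Product: 17 CNP0263368.1, (2S,3S,5S,6S)-2,3-epoxy-5-[(4E)-6-hydroxy-6-methyl-3-oxohepta-1,4-dien-2-yl]-2-methyl-1-oxocyclohexan-6-yl tiglate
Conditions: Dess–Martin periodinane, pyridine, CH2Cl2, 0 °C → rt
Reagents that add atoms: none
Why: Dess–Martin oxidation of the secondary C1 carbinol to the ketone under buffered, non-basic conditions; the tertiary alcohol cannot be oxidised, C6 (now α to the ketone) already carries its tiglate in the more stable arrangement trans to C5 and sees no base, and the oxirane configuration set in step 4 is retained.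

**Compound list**

1 | (R)-carvone, (5R)-2-methyl-5-(prop-1-en-2-yl)cyclohex-2-en-1-one | CC(=C)[C@@H]1CC=C(C)C(=O)C1 | starting material
2 | trimethylsilyl dienol ether of 1 (C1=C6 and C2=C3 double bonds, 5R) | C=C(C)[C@@H]1CC=C(C)C(O[Si](C)(C)C)=C1 | intermediate
3 | (5S,6S)-6-(trimethylsilyloxy)carvone | C=C(C)[C@@H]1CC=C(C)C(=O)[C@H]1O[Si](C)(C)C | intermediate
4 | (5S,6S)-6-hydroxycarvone | C=C(C)[C@@H]1CC=C(C)C(=O)[C@H]1O | intermediate
5 | tiglic acid, (E)-2-methylbut-2-enoic acid | C/C=C(\C)C(=O)O | starting material
6 | (5S,6S)-6-(tigloyloxy)carvone | C=C(C)[C@@H]1CC=C(C)C(=O)[C@H]1OC(=O)/C(C)=C/C | intermediate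
7 | (1S,5S,6S)-1-hydroxy-2-methyl-5-(prop-1-en-2-yl)cyclohex-2-en-6-yl tiglate | C=C(C)[C@@H]1CC=C(C)[C@H](O)[C@H]1OC(=O)/C(C)=C/C | intermediate
8 | (1R,2R,3S,5S,6S)-2,3-epoxy-1-hydroxy-2-methyl-5-(prop-1-en-2-yl)cyclohexan-6-yl tiglate | C=C(C)[C@@H]1C[C@@H]2O[C@]2(C)[C@H](O)[C@H]1OC(=O)/C(C)=C/C | intermediate
9 | (1R,2S,3S,5S,6S)-2,3-epoxy-2-methyl-5-(prop-1-en-2-yl)-1-(triethylsilyloxy)cyclohexan-6-yl tiglate | C=C(C)[C@@H]1C[C@@H]2O[C@]2(C)[C@H](O[Si](CC)(CC)CC)[C@H]1OC(=O)/C(C)=C/C | intermediate
10 | (1R,2S,3S,5R,6S)-5-acetyl-2,3-epoxy-2-methyl-1-(triethylsilyloxy)cyclohexan-6-yl tiglate | CC(=O)[C@@H]1C[C@@H]2O[C@]2(C)[C@H](O[Si](CC)(CC)CC)[C@H]1OC(=O)/C(C)=C/C | intermediate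
11 | (1R,2S,3S,5R,6S)-2,3-epoxy-2-methyl-1-(triethylsilyloxy)-5-[1-(trifluoromethylsulfonyloxy)ethenyl]cyclohexan-6-yl tiglate | C=C(OS(=O)(=O)C(F)(F)F)[C@@H]1C[C@@H]2O[C@]2(C)[C@H](O[Si](CC)(CC)CC)[C@H]1OC(=O)/C(C)=C/C | intermediate
12 | 2-methylbut-3-yn-2-ol | CC(C)(O)C#C | starting material
13 | (E)-2-methyl-4-(tributylstannyl)but-3-en-2-ol | CC(C)(O)/C=C/[Sn](CCCC)(CCCC)CCCC | intermediate
14 | carbon monoxide | [C-]#[O+] | starting material
15 | (1R,2S,3S,5S,6S)-2,3-epoxy-5-[(4E)-6-hydroxy-6-methyl-3-oxohepta-1,4-dien-2-yl]-2-methyl-1-(triethylsilyloxy)cyclohexan-6-yl tiglate | C=C(C(=O)/C=C/C(C)(C)O)[C@@H]1C[C@@H]2O[C@]2(C)[C@H](O[Si](CC)(CC)CC)[C@H]1OC(=O)/C(C)=C/C | intermediate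
16 | (1R,2R,3S,5S,6S)-2,3-epoxy-1-hydroxy-5-[(4E)-6-hydroxy-6-methyl-3-oxohepta-1,4-dien-2-yl]-2-methylcyclohexan-6-yl tiglate | C=C(C(=O)/C=C/C(C)(C)O)[C@@H]1C[C@@H]2O[C@]2(C)[C@H](O)[C@H]1OC(=O)/C(C)=C/C | intermediate
17 | CNP0263368.1, (2S,3S,5S,6S)-2,3-epoxy-5-[(4E)-6-hydroxy-6-methyl-3-oxohepta-1,4-dien-2-yl]-2-methyl-1-oxocyclohexan-6-yl tiglate | C=C(C(=O)/C=C/C(C)(C)O)[C@@H]1C[C@@H]2O[C@]2(C)C(=O)[C@H]1OC(=O)/C(C)=C/C | target

**Step count**

Total: 11 steps. Longest linear sequence: 10 steps (steps 1–7 and 9–11 from (R)-carvone); step 8 is the one-step stannane branch.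

**Steps most likely to fail**

Step 7 (enol triflate). The terminal enolate may pass its proton to C5 and expel tiglic acid by β-elimination, or the tigloyl group may shift from O6 to the enolate carbon C7' before O-sulfonylation. The fallback brings the ester in only after the triflate exists. It sets out from 4, whose C6 hydroxyl would be masked with 4-methoxybenzyl 2,2,2-trichloroacetimidate and La(OTf)3 (cat.) in toluene to give the 6-O-(4-methoxybenzyl) ether F1. The operations of steps 3 to 7 would then be repeated on this ether-protected series: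
- Luche reduction to the allylic alcohol F2;
- VO(acac)2/t-BuOOH to the epoxy alcohol F3;
- Et3SiCl/imidazole to the triethylsilyl ether F4;
- OsO4/NaIO4 to the methyl ketone F5;
- KN(SiMe3)2 and the triflimide to the enol triflate F6, which carries no acyl group.

DDQ in CH2Cl2/pH 7 buffer would then free the C6 hydroxyl to give the C6 alcohol F7, and Steglich esterification with 5 comes back to the route at 11.

Step 9 (carbonylative coupling). Direct alkenyl–alkenyl coupling may outrun CO uptake, or the cross-conjugated dienone may be consumed by cyclisation or oligomerisation during heating. The fallback builds the ketone by carbonyl addition at room temperature and sets out from 11 and 13.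
- Palladium-catalysed formylation of 11 (Pd(PPh3)4, CO, Bu3SnH added slowly, LiCl, THF, 50 °C) should give the 2-substituted acrolein F8.
- Iododestannylation of 13 with I2 in CH2Cl2 at 0 °C should give (E)-4-iodo-2-methylbut-3-en-2-ol F9.
- Nozaki–Hiyama–Kishi coupling of the two (CrCl2, NiCl2 cat., DMSO, rt) should give the divinyl carbinol F10 as a mixture of C8 epimers.
- Dess–Martin oxidation comes back to the route at 15.

Step 10 (desilylation). The freed C1 hydroxyl, fluoride or pyridine may add to the C7'=C7–C8=O enone, or the dienone may oligomerise while the silyl ether is cleaved. The fallback reverses the order so that the dienone is formed last. It sets out from 11: HF·pyridine should give the C1 carbinol F11, and Dess–Martin oxidation the epoxy ketone triflate F12. F12 would then be coupled with 13 and 14 (Pd2(dba)3, AsPh3, LiCl, CO, THF, 45 °C, kept mild to spare the α,β-epoxy ketone), which comes back to the route at 17.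

**Further compounds**

F1 | step 7 | 6-O-(4-methoxybenzyl) ether of 4 | C=C(C)[C@@H]1CC=C(C)C(=O)[C@H]1OCc2ccc(OC)cc2
F2 | step 7 | 6-O-(4-methoxybenzyl) analogue of 7 (C1 allylic alcohol) | C=C(C)[C@@H]1CC=C(C)[C@H](O)[C@H]1OCc2ccc(OC)cc2
F3 | step 7 | 6-O-(4-methoxybenzyl) analogue of 8 (epoxy alcohol) | C=C(C)[C@@H]1C[C@@H]2O[C@]2(C)[C@H](O)[C@H]1OCc3ccc(OC)cc3
F4 | step 7 | 6-O-(4-methoxybenzyl) analogue of 9 (triethylsilyl ether) | C=C(C)[C@@H]1C[C@@H]2O[C@]2(C)[C@H](O[Si](CC)(CC)CC)[C@H]1OCc3ccc(OC)cc3
F5 | step 7 | 6-O-(4-methoxybenzyl) analogue of 10 (methyl ketone) | CC(=O)[C@@H]1C[C@@H]2O[C@]2(C)[C@H](O[Si](CC)(CC)CC)[C@H]1OCc3ccc(OC)cc3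
F6 | step 7 | 6-O-(4-methoxybenzyl) analogue of 11 (enol triflate) | C=C(OS(=O)(=O)C(F)(F)F)[C@@H]1C[C@@H]2O[C@]2(C)[C@H](O[Si](CC)(CC)CC)[C@H]1OCc3ccc(OC)cc3
F7 | step 7 | C6 alcohol of the enol triflate (1-O-triethylsilyl) | C=C(OS(=O)(=O)C(F)(F)F)[C@@H]1C[C@@H]2O[C@]2(C)[C@H](O[Si](CC)(CC)CC)[C@H]1O
F8 | step 9 | 2-substituted acrolein (C7 carries CHO and the C7' methylene; 1-O-triethylsilyl, 6-O-tigloyl) | C=C(C=O)[C@@H]1C[C@@H]2O[C@]2(C)[C@H](O[Si](CC)(CC)CC)[C@H]1OC(=O)/C(C)=C/C
F9 | step 9 | (E)-4-iodo-2-methylbut-3-en-2-ol | CC(C)(O)/C=C/I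
F10 | step 9 | divinyl carbinol, C8 alcohol of 15 (both C8 epimers) | C=C(C(O)/C=C/C(C)(C)O)[C@@H]1C[C@@H]2O[C@]2(C)[C@H](O[Si](CC)(CC)CC)[C@H]1OC(=O)/C(C)=C/C
F11 | step 10 | C1 carbinol of the enol triflate (6-O-tigloyl) | C=C(OS(=O)(=O)C(F)(F)F)[C@@H]1C[C@@H]2O[C@]2(C)[C@H](O)[C@H]1OC(=O)/C(C)=C/C
F12 | step 10 | C1 ketone of the enol triflate (epoxy ketone triflate, 6-O-tigloyl) | C=C(OS(=O)(=O)C(F)(F)F)[C@@H]1C[C@@H]2O[C@]2(C)C(=O)[C@H]1OC(=O)/C(C)=C/C
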